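In Saturday's run, which is short of partner, the starting material falls by 8.2 percentage points from 0.667 h to 2.00 h while the target falls by 8.7 points. I read this as a fork: a molecule of starting material that finds no partner takes a target with it.

| setting | Monday's | Saturday's | flask |
|---|---|---|---|
| starting material | 0.10 M | 0.15 M | 0.10 M |
| partner | 0.12 M | 0.12 M | 0.120 M |
| remark | the very flask that is asked about, followed so far | run made earlier |  |
| time |  |  | 6.0 h |

| run | time / h | target / % | starting material / % |
|---|---|---|---|
| Monday's | 0.167 | 77.9 | 18.5 |
| Monday's | 0.500 | 95.8 | 0.8 |
| Monday's | 0.833 | 94.8 | 1.1 |
| Monday's | 1.33 | 96.9 | 0 |
| Monday's | 2.00 | 96.5 | 0 |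
| Monday's | 2.50 | 92.9 | 0.5 |
| Monday's | 3.00 | 94.5 | 1.2 |
| Saturday's | 0.133 | 68.9 | 28.4 |
| Saturday's | 0.333 | 73.8 | 16.0 |
| Saturday's | 0.667 | 72.4 | 10.8 |
| Saturday's | 1.00 | 69.1 | 7.4 |
| Saturday's | 1.33 | 64.6 | 5.4 |
| Saturday's | 2.00 | 63.7 | 2.6 |
| Saturday's | 2.50 | 64.2 | 3.9 |

(standard deviation of a reading: 1 percentage point)

* at 6.0 h, what has stopped the reaction, if anything has (the partner has run out first / all of the starting material has reacted / it is still moving)
* target at 6.0 h, in percent of the starting material charged

- the numbers in the tables scatter by 1 percentage point (one standard deviation)
- the reaction counts as stopped when no species that holds the starting material changes by six tenths of a point or more over the second half of the time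

Now I follow the molecules. One that takes the partner raises target minus starting material by two molecules' worth, and one that takes a target leaves that difference unchanged. So the difference climbs with partner used, and with the whole partner charge used it should stand at what I call the partner ceiling, 2[partner]/[starting material] − 1 on the charges, as a fraction of the starting material charged.

This gives two ways to one number. Saturday's charges give 60.0%, and its readings from 0.667 h on give a mean difference of 60.8%. The two agree within the scatter, and one comes from the charges, the other from the readings.

For the asked flask the ceiling is 140%, while Monday's target from 0.500 h on averages 95.2%. Here the ceiling cheats: it lies above the whole charge, so the difference must stop earlier, with the starting material, the limiting reagent, which Monday's run reads at 0% at 2.00 h. For the target in the asked flask I commit to the reading, about 95.2%.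

The forecast says all of the starting material has reacted, with target 95% (range 93% to 96.5%), and holds that “Nothing in the data shows the target degrading in excess partner”.

At 6.0 h the flask's answer is that all of the starting material has reacted, with target 95.0%, so the forecast held. With 0% of the starting material left in this flask, the difference is the target, which stands below the ceiling, and half the gap, reckoned as 18.7% of the partner's charge, is partner left.

    starting material + partner + released group → target + 2 released group (k = 85.0 M⁻² min⁻¹)
    starting material + partner → target + released group (k = 0.0170 M⁻¹ min⁻¹)
    starting material + target → side product (k = 0.130 M⁻¹ min⁻¹)

At 0.114 h in this flask target is made 47.0 times faster than it is used up, each step taken net. Its half-life by the side step there, 1.8 h, is short against 6.0 h, yet by 0.600 h the starting material is down to 0.0709%.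

A second flask, like this one but with 0.40 M of starting material, has a ceiling of −40.0%, so with its partner charge used, target minus starting material should stand there. Computed, it holds 40.0% starting material, 0.00991% target and 0% partner.

The readings are simulated on assumed constants.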